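**Retrosynthetic overview**
1. Target 29 ⇐ C8–O acylation of hemiketal 23 with N‑methylurocanic acid 26 (the dihydrofuran O‑bridge closes last); C7–CH3 from MeCeCl2 on bridged hydroxypyranone 22; 22 from Achmatowicz oxidation of furanophane 20.
2. Ten‑membered ring (third ring): C3–C4 bond by a new Pd‑catalysed intramolecular furan C–H alkenylation with a (Z)‑α‑bromoenoate (18 → 19).
3. Cyclohexene (second ring; C1–C10 bond, C1 and C10 stereocentres, C11=C12): boat Ireland–Claisen ring contraction of the 4,6‑trans δ‑lactone 12 carrying a Z‑alkenyl group.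
4. δ‑Lactone (first ring, later sacrificed): Brown allylation of Z‑enal 7, acryloylation, ring‑closing metathesis, Cu‑catalysed i‑PrMgCl 1,4‑addition (sets C14).
5. Z‑enal 7 from ethyl 3‑(furan‑2‑yl)‑3‑oxopropanoate 1 (transfer hydrogenation sets C8, Still–Gennari olefination sets the Z‑alkene); ring order: lactone → cyclohexene → ten‑membered ring → pyranone → dihydrofuran hemiketal.

Assumption: the SMILES is taken literally, i.e. 1R,4R,7S,8S,10R,14R with the locants used below (C1/C10 = ring fusion, C14 bears i‑Pr, C11 bears CH3, C3 bears CO2Me, C4 and C7 carry the oxygen bridge, C8 the ester oxygen), so that on the cyclohexene the C1–C2 bond is cis to i‑Pr and trans to the C10–C9 bond; the route is built for exactly this arrangement.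

**Route**

Step 1
Reactants: 1 ethyl 3-(furan-2-yl)-3-oxopropanoate
Product: 2 ethyl (3S)-3-(furan-2-yl)-3-hydroxypropanoate
Conditions: RuCl[(S,S)-TsDPEN](p-cymene) (1 mol %), HCO2H/Et3N (5:2), DMF, 25 °C
Reagents that add atoms: none
Why: Noyori asymmetric transfer hydrogenation, in which the furyl group takes the aryl position of the CH–π‑controlled outer‑sphere transition state so that the (S,S)‑ligand delivers hydride to give the 3S carbinol (C8 of the target).

Step 2
Reactants: 2 ethyl (3S)-3-(furan-2-yl)-3-hydroxypropanoate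
Product: 3 ethyl (3S)-3-[(tert-butyldimethylsilyl)oxy]-3-(furan-2-yl)propanoate
Conditions: t-BuMe2SiCl, imidazole, DMF, 25 °C
Reagents that add atoms: tert-butyldimethylsilyl chloride, CC(C)(C)[Si](C)(C)Cl
Why: Imidazole‑promoted O‑silylation protects the acid‑labile furyl carbinol without touching the stereocentre.

Step 3
Reactants: 3 ethyl (3S)-3-[(tert-butyldimethylsilyl)oxy]-3-(furan-2-yl)propanoate
Product: 4 (3S)-3-[(tert-butyldimethylsilyl)oxy]-3-(furan-2-yl)propanal
Conditions: i-Bu2AlH (1.1 equiv), CH2Cl2, −78 °C; aq. potassium sodium tartrate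
Reagents that add atoms: none
Why: Partial ester reduction, because the tetrahedral aluminium hemiacetal is stable at −78 °C and releases the aldehyde only on work‑up; the β‑stereocentre cannot epimerise.

Step 4
Reactants: 4 (3S)-3-[(tert-butyldimethylsilyl)oxy]-3-(furan-2-yl)propanal
Product: 5 ethyl (2Z,5S)-5-[(tert-butyldimethylsilyl)oxy]-5-(furan-2-yl)-2-methylpent-2-enoate
Conditions: (CF3CH2O)2P(O)CH(CH3)CO2Et, KN(SiMe3)2, 18-crown-6, THF, −78 °C
Reagents that add atoms: ethyl 2-[bis(2,2,2-trifluoroethoxy)phosphoryl]propanoate, CCOC(=O)C(C)P(=O)(OCC(F)(F)F)OCC(F)(F)F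
Why: Still–Gennari variant of the Horner–Wadsworth–Emmons reaction, in which the electron‑poor phosphonate with a dissociated potassium ion eliminates fast from the kinetic adduct and gives the Z‑trisubstituted enoate (ester cis to C9).

Step 5
Reactants: 5 ethyl (2Z,5S)-5-[(tert-butyldimethylsilyl)oxy]-5-(furan-2-yl)-2-methylpent-2-enoate
Product: 6 (2Z,5S)-5-[(tert-butyldimethylsilyl)oxy]-5-(furan-2-yl)-2-methylpent-2-en-1-ol
Conditions: i-Bu2AlH (2.5 equiv), CH2Cl2, −78 → 0 °C; aq. potassium sodium tartrate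
Reagents that add atoms: none
Why: 1,2‑Reduction of the enoate by the aluminium hydride gives the allylic alcohol with the Z geometry retained.

Step 6
Reactants: 6 (2Z,5S)-5-[(tert-butyldimethylsilyl)oxy]-5-(furan-2-yl)-2-methylpent-2-en-1-ol
Product: 7 (2Z,5S)-5-[(tert-butyldimethylsilyl)oxy]-5-(furan-2-yl)-2-methylpent-2-enal
Conditions: Dess–Martin periodinane, NaHCO3, CH2Cl2, 0 °C
Reagents that add atoms: none
Why: Dess–Martin oxidation under buffered, non‑isomerising conditions gives the Z‑enal, which is used at once.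

Step 7
Reactants: 7 (2Z,5S)-5-[(tert-butyldimethylsilyl)oxy]-5-(furan-2-yl)-2-methylpent-2-enal
Product: 9 (4R,5Z,8S)-8-[(tert-butyldimethylsilyl)oxy]-8-(furan-2-yl)-5-methylocta-1,5-dien-4-ol, via diisopinocampheylborinate 8 (not isolated)
Conditions: (+)-Ipc2B(allyl), Et2O, −78 °C; then NaOH, H2O2, 0 → 25 °C
Reagents that add atoms: (+)-B-allyldiisopinocampheylborane (from (−)-α-pinene), C=CCB([C@H]1C[C@H]2C[C@@H]([C@@H]1C)C2(C)C)[C@H]1C[C@H]2C[C@@H]([C@@H]1C)C2(C)C
Why: Brown allylboration through a closed chair‑like six‑membered transition state, in which the isopinocampheyl groups of the (+)‑reagent direct allyl transfer to the Re face of the enal and set the temporary 4R carbinol (C12) under reagent control without Z/E isomerisation.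

Step 8
Reactants: 9 (4R,5Z,8S)-8-[(tert-butyldimethylsilyl)oxy]-8-(furan-2-yl)-5-methylocta-1,5-dien-4-ol
Product: 10 (4R,5Z,8S)-8-[(tert-butyldimethylsilyl)oxy]-8-(furan-2-yl)-5-methylocta-1,5-dien-4-yl prop-2-enoate
Conditions: acryloyl chloride, Et3N, DMAP (cat.), CH2Cl2, −20 → 0 °C
Reagents that add atoms: acryloyl chloride, C=CC(=O)Cl
Why: O‑Acylation with an acid chloride proceeds at oxygen with retention at C12.

Step 9
Reactants: 10 (4R,5Z,8S)-8-[(tert-butyldimethylsilyl)oxy]-8-(furan-2-yl)-5-methylocta-1,5-dien-4-yl prop-2-enoate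
Product: 11 (6R)-6-[(2Z,5S)-5-[(tert-butyldimethylsilyl)oxy]-5-(furan-2-yl)pent-2-en-2-yl]-5,6-dihydro-2H-pyran-2-one
Conditions: second-generation Grubbs catalyst (5 mol %), CH2Cl2 (0.005 M), 40 °C
Reagents that add atoms: none
Why: Ring‑closing metathesis, in which the catalyst loads on the terminal alkene and closes onto the acrylate while the hindered trisubstituted Z‑alkene stays out.

Step 10
Reactants: 11 (6R)-6-[(2Z,5S)-5-[(tert-butyldimethylsilyl)oxy]-5-(furan-2-yl)pent-2-en-2-yl]-5,6-dihydro-2H-pyran-2-one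
Product: 12 (4S,6R)-6-[(2Z,5S)-5-[(tert-butyldimethylsilyl)oxy]-5-(furan-2-yl)pent-2-en-2-yl]-4-(propan-2-yl)oxan-2-one
Conditions: i-PrMgCl, CuBr·SMe2 (10 mol %), THF, −78 °C; then H2O
Reagents that add atoms: isopropylmagnesium chloride, CC(C)[Mg]Cl
Why: Copper‑catalysed conjugate addition, in which the isopropyl group adds axially to the half‑chair enoate anti to the pseudo‑equatorial C6 alkenyl group and gives the 4,6‑trans lactone (C14, R in the target), the hindered allylic C–O bond not being displaced at −78 °C.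

Step 11
Reactants: 12 (4S,6R)-6-[(2Z,5S)-5-[(tert-butyldimethylsilyl)oxy]-5-(furan-2-yl)pent-2-en-2-yl]-4-(propan-2-yl)oxan-2-one
Product: 15 (1S,2R,6R)-2-[(2S)-2-[(tert-butyldimethylsilyl)oxy]-2-(furan-2-yl)ethyl]-3-methyl-6-(propan-2-yl)cyclohex-3-ene-1-carboxylic acid, via silyl ketene acetal 13 (not isolated), via trimethylsilyl ester 14 (not isolated)
Conditions: LiN(i-Pr)2, THF, −78 °C; Me3SiCl/Et3N, −78 → 25 °C; toluene, 110 °C; then H2O
Reagents that add atoms: none
Why: Ireland–Claisen rearrangement of a lactone enolate (ring contraction), in which the ring forces a boat‑like [3,3] transition state so that the C1–C10 bond forms on the lactone face carrying the alkenyl group (opposite to i‑Pr, hence CO2H cis to i‑Pr) and the Z‑alkene places C9 trans to CO2H, setting C1, C10 and the C11=C12 bond in one step.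

Step 12
Reactants: 15 (1S,2R,6R)-2-[(2S)-2-[(tert-butyldimethylsilyl)oxy]-2-(furan-2-yl)ethyl]-3-methyl-6-(propan-2-yl)cyclohex-3-ene-1-carboxylic acid
Product: 16 [(1S,2R,6R)-2-[(2S)-2-[(tert-butyldimethylsilyl)oxy]-2-(furan-2-yl)ethyl]-3-methyl-6-(propan-2-yl)cyclohex-3-en-1-yl]methanol
Conditions: LiAlH4, THF, 0 → 40 °C; then H2O
Reagents that add atoms: none
Why: Hydride reduction of the carboxylic acid gives the primary alcohol, and silyl ether, furan and alkene are inert to LiAlH4.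

Step 13
Reactants: 16 [(1S,2R,6R)-2-[(2S)-2-[(tert-butyldimethylsilyl)oxy]-2-(furan-2-yl)ethyl]-3-methyl-6-(propan-2-yl)cyclohex-3-en-1-yl]methanol
Product: 17 (1S,2R,6R)-2-[(2S)-2-[(tert-butyldimethylsilyl)oxy]-2-(furan-2-yl)ethyl]-3-methyl-6-(propan-2-yl)cyclohex-3-ene-1-carbaldehyde
Conditions: Dess–Martin periodinane, NaHCO3, CH2Cl2, 0 → 25 °C
Reagents that add atoms: none
Why: Dess–Martin oxidation, buffered so that the α‑stereocentre C1 of the aldehyde does not epimerise.

Step 14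
Reactants: 17 (1S,2R,6R)-2-[(2S)-2-[(tert-butyldimethylsilyl)oxy]-2-(furan-2-yl)ethyl]-3-methyl-6-(propan-2-yl)cyclohex-3-ene-1-carbaldehyde
Product: 18 methyl (2Z)-2-bromo-3-[(1S,2R,6R)-2-[(2S)-2-[(tert-butyldimethylsilyl)oxy]-2-(furan-2-yl)ethyl]-3-methyl-6-(propan-2-yl)cyclohex-3-en-1-yl]prop-2-enoate
Conditions: Ph3P=CHCO2Me, N-bromosuccinimide, CH2Cl2, −20 °C (30 min); then 17, 25 °C
Reagents that add atoms: methyl (triphenylphosphoranylidene)acetate, COC(=O)C=P(c1ccccc1)(c1ccccc1)c1ccccc1; N-bromosuccinimide, O=C1CCC(=O)N1Br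
Why: Wittig olefination with a stabilised α‑bromo ylide made in the flask, in which reversible oxaphosphetane formation puts the ester trans to C1 (Br cis to C1, Z) and the weakly basic ylide does not epimerise C1.

Step 15
Reactants: 18 methyl (2Z)-2-bromo-3-[(1S,2R,6R)-2-[(2S)-2-[(tert-butyldimethylsilyl)oxy]-2-(furan-2-yl)ethyl]-3-methyl-6-(propan-2-yl)cyclohex-3-en-1-yl]prop-2-enoate
Product: 19 furanophane silyl ether (ten-membered ring C1–C10 closed by the C3–C4 bond; furan = C4–C7; C2=C3 bears CO2Me trans to C1; C8–OSiMe2t-Bu; 1R,8S,10R,14R)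
Conditions: Pd(OAc)2 (10 mol %), PCy3·HBF4 (20 mol %), t-BuCO2H (30 mol %), K2CO3, toluene, 100 °C, slow addition (final 0.002 M)
Reagents that add atoms: none
Why: Proposed new method: Pd(OAc)2/PCy3/pivalate‑catalysed macrocyclising C–H alkenylation of a furan by a tethered (Z)‑α‑bromoenoate, in which zerovalent palladium inserts into the activated C(sp2)–Br bond, the pivalate ligand removes the only free furan α‑hydrogen (C4–H) by concerted metalation–deprotonation and irreversible C–C reductive elimination closes the C3–C4 bond with the C1/C4‑cis alkene geometry the ring demands (no stereocentre is touched); the closest known reaction type is the intermolecular Pd/pivalate direct C5‑arylation and ‑alkenylation of 2‑alkylfurans with aryl and alkenyl bromides together with macrocyclising direct C–H arylations, none shown for a strained [6](2,5)furanophane or an α‑bromoenoate partner.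

Step 16
Reactants: 19 furanophane silyl ether
Product: 20 furanophane carbinol (as 19 with C8–OH; 1R,8S,10R,14R)
Conditions: Bu4NF, AcOH, THF, 0 → 25 °C
Reagents that add atoms: none
Why: Fluoride‑mediated desilylation driven by Si–F bond formation, buffered with AcOH to spare the enoate and the sensitive furyl carbinol.

Step 17
Reactants: 20 furanophane carbinol
Product: 22 bridged hydroxypyranone (O8 bonded to C4; C4–OH; C5=C6; C7=O; 1R,4S,8S,10R,14R), via ene-dione 21 (not isolated)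
Conditions: VO(acac)2 (5 mol %), t-BuOOH, CH2Cl2, 0 → 25 °C
Reagents that add atoms: tert-butyl hydroperoxide, CC(C)(C)OO
Why: Achmatowicz rearrangement, in which hydroxyl‑directed epoxidation of the furan bond next to the carbinol opens to the Z‑ene‑dione and O8 closes onto C4 to give the 6‑hydroxypyranone, the C4 configuration being fixed by the bridge and the remote trisubstituted alkene left alone.

Step 18
Reactants: 22 bridged hydroxypyranone
Product: 23 bridged pyranose diol (as 22 with C7(OH)(CH3), CH3 trans to C9; 1R,4S,7S,8S,10R,14R)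
Conditions: MeLi, CeCl3, THF, −78 °C; then H2O
Reagents that add atoms: methyllithium, [Li]C
Why: Organocerium 1,2‑addition, chemoselective for the ketone over the enoate, in which MeCeCl2 attacks C7 from the exo face of the bridged pyranone anti to the C8–C9 bond and sets the C7 quaternary centre (S).

Step 19
Reactants: 24 1-methyl-1H-imidazole-4-carbaldehyde
Product: 26 (2E)-3-(1-methyl-1H-imidazol-4-yl)prop-2-enoic acid, via alkylidenemalonic acid 25 (not isolated)
Conditions: malonic acid, pyridine, piperidine (cat.), 100 °C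
Reagents that add atoms: malonic acid, OC(=O)CC(O)=O
Why: Knoevenagel–Doebner condensation followed by decarboxylation in pyridine gives the thermodynamically favoured E‑acrylic acid.

Step 20
Reactants: 23 bridged pyranose diol; 26 (2E)-3-(1-methyl-1H-imidazol-4-yl)prop-2-enoic acid
Product: 29 target (1R,4R,7S,8S,10R,14R), via mixed pivalic anhydride 27 (not isolated), via furanose hemiketal 28 (not isolated)
Conditions: 26, t-BuCOCl, Et3N, THF, 0 °C; then 23, DMAP, toluene, 40 °C
Reagents that add atoms: none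
Why: Mixed‑anhydride esterification under Curtin–Hammett control, in which base‑mediated ring–chain tautomerism turns the pyranose into the dihydrofuran hemiketal 28 (C4 configuration fixed by the C7–O bridge) whose only unhindered hydroxyl, the secondary C8–OH, is acylated at the unshielded urocanoyl carbonyl while the tertiary hydroxyls stay free.

**Compound list**

1 | ethyl 3-(furan-2-yl)-3-oxopropanoate | CCOC(=O)CC(=O)c1ccco1 | starting material
2 | ethyl (3S)-3-(furan-2-yl)-3-hydroxypropanoate | CCOC(=O)C[C@H](O)c1ccco1 | intermediate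
3 | ethyl (3S)-3-[(tert-butyldimethylsilyl)oxy]-3-(furan-2-yl)propanoate | CCOC(=O)C[C@H](O[Si](C)(C)C(C)(C)C)c1ccco1 | intermediate
4 | (3S)-3-[(tert-butyldimethylsilyl)oxy]-3-(furan-2-yl)propanal | O=CC[C@H](O[Si](C)(C)C(C)(C)C)c1ccco1 | intermediate
5 | ethyl (2Z,5S)-5-[(tert-butyldimethylsilyl)oxy]-5-(furan-2-yl)-2-methylpent-2-enoate | CCOC(=O)/C(C)=C\C[C@H](O[Si](C)(C)C(C)(C)C)c1ccco1 | intermediate
6 | (2Z,5S)-5-[(tert-butyldimethylsilyl)oxy]-5-(furan-2-yl)-2-methylpent-2-en-1-ol | OC/C(C)=C\C[C@H](O[Si](C)(C)C(C)(C)C)c1ccco1 | intermediate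
7 | (2Z,5S)-5-[(tert-butyldimethylsilyl)oxy]-5-(furan-2-yl)-2-methylpent-2-enal | O=C/C(C)=C\C[C@H](O[Si](C)(C)C(C)(C)C)c1ccco1 | intermediate
8 | diisopinocampheylborinate of 9 | C=CC[C@@H](OB([C@H]1C[C@H]2C[C@@H]([C@@H]1C)C2(C)C)[C@H]1C[C@H]2C[C@@H]([C@@H]1C)C2(C)C)/C(C)=C\C[C@H](O[Si](C)(C)C(C)(C)C)c1ccco1 | intermediate
9 | (4R,5Z,8S)-8-[(tert-butyldimethylsilyl)oxy]-8-(furan-2-yl)-5-methylocta-1,5-dien-4-ol | C=CC[C@@H](O)/C(C)=C\C[C@H](O[Si](C)(C)C(C)(C)C)c1ccco1 | intermediate
10 | (4R,5Z,8S)-8-[(tert-butyldimethylsilyl)oxy]-8-(furan-2-yl)-5-methylocta-1,5-dien-4-yl prop-2-enoate | C=CC[C@@H](OC(=O)C=C)/C(C)=C\C[C@H](O[Si](C)(C)C(C)(C)C)c1ccco1 | intermediate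
11 | (6R)-6-[(2Z,5S)-5-[(tert-butyldimethylsilyl)oxy]-5-(furan-2-yl)pent-2-en-2-yl]-5,6-dihydro-2H-pyran-2-one | O=C1C=CC[C@@H](O1)/C(C)=C\C[C@H](O[Si](C)(C)C(C)(C)C)c1ccco1 | intermediate
12 | (4S,6R)-6-[(2Z,5S)-5-[(tert-butyldimethylsilyl)oxy]-5-(furan-2-yl)pent-2-en-2-yl]-4-(propan-2-yl)oxan-2-one (4,6-trans) | O=C1C[C@@H](C(C)C)C[C@@H](O1)/C(C)=C\C[C@H](O[Si](C)(C)C(C)(C)C)c1ccco1 | intermediate
13 | trimethylsilyl ketene acetal of 12 | C[Si](C)(C)OC1=C[C@@H](C(C)C)C[C@@H](O1)/C(C)=C\C[C@H](O[Si](C)(C)C(C)(C)C)c1ccco1 | intermediate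
14 | trimethylsilyl ester of 15 | C[Si](C)(C)OC(=O)[C@H]1[C@@H](C(C)C)CC=C(C)[C@@H]1C[C@H](O[Si](C)(C)C(C)(C)C)c1ccco1 | intermediate
15 | (1S,2R,6R)-2-[(2S)-2-[(tert-butyldimethylsilyl)oxy]-2-(furan-2-yl)ethyl]-3-methyl-6-(propan-2-yl)cyclohex-3-ene-1-carboxylic acid | OC(=O)[C@H]1[C@@H](C(C)C)CC=C(C)[C@@H]1C[C@H](O[Si](C)(C)C(C)(C)C)c1ccco1 | intermediate
16 | [(1S,2R,6R)-2-[(2S)-2-[(tert-butyldimethylsilyl)oxy]-2-(furan-2-yl)ethyl]-3-methyl-6-(propan-2-yl)cyclohex-3-en-1-yl]methanol | OC[C@H]1[C@@H](C(C)C)CC=C(C)[C@@H]1C[C@H](O[Si](C)(C)C(C)(C)C)c1ccco1 | intermediate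
17 | (1S,2R,6R)-2-[(2S)-2-[(tert-butyldimethylsilyl)oxy]-2-(furan-2-yl)ethyl]-3-methyl-6-(propan-2-yl)cyclohex-3-ene-1-carbaldehyde | O=C[C@H]1[C@@H](C(C)C)CC=C(C)[C@@H]1C[C@H](O[Si](C)(C)C(C)(C)C)c1ccco1 | intermediate
18 | methyl (2Z)-2-bromo-3-[(1S,2R,6R)-2-[(2S)-2-[(tert-butyldimethylsilyl)oxy]-2-(furan-2-yl)ethyl]-3-methyl-6-(propan-2-yl)cyclohex-3-en-1-yl]prop-2-enoate | COC(=O)/C(Br)=C/[C@H]1[C@@H](C(C)C)CC=C(C)[C@@H]1C[C@H](O[Si](C)(C)C(C)(C)C)c1ccco1 | intermediate
19 | furanophane silyl ether (C3–C4 bond closed; furan C4–C7; C8–OSiMe2t-Bu; 1R,8S,10R,14R) | COC(=O)/C1=C/[C@H]2[C@@H](C(C)C)CC=C(C)[C@@H]2C[C@H](O[Si](C)(C)C(C)(C)C)c2ccc1o2 | intermediate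
20 | furanophane carbinol (C8–OH; 1R,8S,10R,14R) | COC(=O)/C1=C/[C@H]2[C@@H](C(C)C)CC=C(C)[C@@H]2C[C@H](O)c2ccc1o2 | intermediate
21 | macrocyclic (5Z)-4,7-dione with C8–OH (1R,8S,10R,14R) | COC(=O)/C1=C/[C@H]2[C@@H](C(C)C)CC=C(C)[C@@H]2C[C@H](O)C(=O)/C=C\C1=O | intermediate
22 | bridged hydroxypyranone (O8–C4 bond, C4–OH, C7=O; 1R,4S,8S,10R,14R) | COC(=O)/C1=C/[C@H]2[C@@H](C(C)C)CC=C(C)[C@@H]2C[C@@H]3O[C@@]1(O)C=CC3=O | intermediate
23 | bridged pyranose diol (C7(OH)(CH3); 1R,4S,7S,8S,10R,14R) | COC(=O)/C1=C/[C@H]2[C@@H](C(C)C)CC=C(C)[C@@H]2C[C@@H]3O[C@@]1(O)C=C[C@]3(C)O | intermediate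
24 | 1-methyl-1H-imidazole-4-carbaldehyde | O=Cc1cn(C)cn1 | starting material
25 | 2-[(1-methyl-1H-imidazol-4-yl)methylidene]propanedioic acid | OC(=O)C(=Cc1cn(C)cn1)C(O)=O | intermediate
26 | (2E)-3-(1-methyl-1H-imidazol-4-yl)prop-2-enoic acid | OC(=O)/C=C/c1cn(C)cn1 | intermediate
27 | (2E)-3-(1-methyl-1H-imidazol-4-yl)prop-2-enoic pivalic anhydride | CC(C)(C)C(=O)OC(=O)/C=C/c1cn(C)cn1 | intermediate
28 | furanose hemiketal triol, the de-acyl target (C4–O–C7 bridge, C4–OH, C8–OH; 1R,4R,7S,8S,10R,14R) | COC(=O)/C1=C/[C@H]2[C@@H](C(C)C)CC=C(C)[C@@H]2C[C@H](O)[C@]2(C)C=C[C@@]1(O)O2 | intermediate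
29 | CNP0372023.1 (1R,4R,7S,8S,10R,14R) | COC(=O)/C1=C/[C@H]2[C@@H](C(C)C)CC=C(C)[C@@H]2C[C@H](OC(=O)/C=C/c2cn(C)cn2)[C@]2(C)C=C[C@@]1(O)O2 | target

**Totals**
Total steps: 20. Longest linear sequence: 19 (steps 1–18, then 20).

**Three steps most likely to fail, with fallbacks**

Step 15 (the proposed new macrocyclising C–H alkenylation; risks are ring strain, oligomerisation and base‑induced γ‑deprotonation of the enoate). The fallback uses known chemistry, an intramolecular Stille coupling, and sets out from alcohol 16. Treatment of 16 with n‑BuLi (2.2 equiv, THF, −78 → 0 °C) deprotonates the O–H and lithiates the free furan α‑position, and Bu3SnCl then gives [(1S,2R,6R)-2-[(2S)-2-[(tert-butyldimethylsilyl)oxy]-2-[5-(tributylstannyl)furan-2-yl]ethyl]-3-methyl-6-(propan-2-yl)cyclohex-3-en-1-yl]methanol F1. Buffered Dess–Martin oxidation gives the corresponding stannyl carbaldehyde F2, and the bromo‑ylide Wittig reaction of step 14 gives the stannyl (Z)-α-bromoenoate F3. Ring closure of F3 with Pd2(dba)3, AsPh3 and CuI in DMF at 45 °C under high dilution, with both coupling partners prefunctionalised, gives 19, where the route is re‑joined.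

Step 18 (methyl addition to the free hydroxypyranone; the hemiketal alkoxide may ring‑open, which would erode site and face selectivity, and the enoate ester may compete). The fallback sets out from 22. MeOH with pyridinium p‑toluenesulfonate converts 22 into the bridged pyranone methyl ketal F4, which cannot ring‑open. MeLi/CeCl3 at −78 °C then adds from the exo face to give the C7‑methyl carbinol methyl ketal F5. Mild hydrolysis (pyridinium p‑toluenesulfonate, acetone/H2O) returns to the route at 23.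

Step 20 (acylation of a tautomerising, hindered alcohol with a poorly soluble heteroaryl acrylic acid). The fallback sets out from 23 and builds the urocanate on the molecule instead. Diethylphosphonoacetic acid, DCC and DMAP acylate the C8–OH of the furanose tautomer with a small, reactive acyl donor to give the C8 diethylphosphonoacetate of the furanose hemiketal F6. A Horner–Wadsworth–Emmons reaction of F6 with aldehyde 24 (LiCl, DBU, MeCN, 25 °C) is E‑selective and comes back to the route at 29.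

**Further compounds**

F1 | step 15 | [(1S,2R,6R)-2-[(2S)-2-[(tert-butyldimethylsilyl)oxy]-2-[5-(tributylstannyl)furan-2-yl]ethyl]-3-methyl-6-(propan-2-yl)cyclohex-3-en-1-yl]methanol | OC[C@H]1[C@@H](C(C)C)CC=C(C)[C@@H]1C[C@H](O[Si](C)(C)C(C)(C)C)c1ccc([Sn](CCCC)(CCCC)CCCC)o1
F2 | step 15 | (1S,2R,6R)-2-[(2S)-2-[(tert-butyldimethylsilyl)oxy]-2-[5-(tributylstannyl)furan-2-yl]ethyl]-3-methyl-6-(propan-2-yl)cyclohex-3-ene-1-carbaldehyde | O=C[C@H]1[C@@H](C(C)C)CC=C(C)[C@@H]1C[C@H](O[Si](C)(C)C(C)(C)C)c1ccc([Sn](CCCC)(CCCC)CCCC)o1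
F3 | step 15 | methyl (2Z)-2-bromo-3-[(1S,2R,6R)-2-[(2S)-2-[(tert-butyldimethylsilyl)oxy]-2-[5-(tributylstannyl)furan-2-yl]ethyl]-3-methyl-6-(propan-2-yl)cyclohex-3-en-1-yl]prop-2-enoate | COC(=O)/C(Br)=C/[C@H]1[C@@H](C(C)C)CC=C(C)[C@@H]1C[C@H](O[Si](C)(C)C(C)(C)C)c1ccc([Sn](CCCC)(CCCC)CCCC)o1
F4 | step 18 | bridged pyranone methyl ketal (22 with C4–OCH3) | COC(=O)/C1=C/[C@H]2[C@@H](C(C)C)CC=C(C)[C@@H]2C[C@@H]3O[C@@]1(OC)C=CC3=O
F5 | step 18 | C7-methyl carbinol methyl ketal (23 with C4–OCH3) | COC(=O)/C1=C/[C@H]2[C@@H](C(C)C)CC=C(C)[C@@H]2C[C@@H]3O[C@@]1(OC)C=C[C@]3(C)O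
F6 | step 20 | C8 diethylphosphonoacetate of furanose hemiketal 28 | COC(=O)/C1=C/[C@H]2[C@@H](C(C)C)CC=C(C)[C@@H]2C[C@H](OC(=O)CP(=O)(OCC)OCC)[C@]2(C)C=C[C@@]1(O)O2
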